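## Retrosynthetic overview

- The dihydropyran is closed last by dehydrative cyclisation of a δ‑hydroxy ketone; its C–Br comes from invertive bromide opening of a reagent‑controlled (Shi) prenyl epoxide.
- The key C–C bond joins the prenyl unit to the carbon between the ring and the acetyl group, by radical allyl transfer (α‑keto radical plus a tertiary allyl sulfone) on the fully halogenated core.
- The ring Br/Cl pair comes from anti addition of PhSeBr to a 4‑substituted 1‑methylcyclohexene, then Se→Cl exchange with a 1,2‑bromine shift.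
- The side‑chain ketone comes from acetyl‑anion addition to the aldehyde of an organocatalytic Diels–Alder adduct (isoprene + acrolein), which sets the ring CH stereocentre.
- Ring order: cyclohexene first (Diels–Alder), dihydropyran last.

Assumption: the side‑chain carbon bearing OH/Br/H in 5–8 and 12–14 is carried as a ~1:1 epimer mixture, because it becomes sp2 in the target.

## Route

**Step 1**
Reactants: 1 isoprene; 2 acrolein
Product: 3 (1S)‑4‑methylcyclohex‑3‑ene‑1‑carbaldehyde
Conditions: 5‑benzyl‑2,2,3‑trimethylimidazolidin‑4‑one·HCl (10 mol %, the enantiomer that gives the S adduct), MeNO2–H2O 95:5, 0 °C→rt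
Reagents that add atoms: none
Why: Iminium‑catalysed enantioselective Diels–Alder reaction with "para" regiochemistry; the catalyst shields one face of the acrolein iminium and sets C1 (about 90% ee expected; the minor series ends as a separable diastereomer once the Shi epoxidation has set the second stereochemical element).

**Step 2**
Reactants: 3; 4 ethyl vinyl ether (as 1‑ethoxyvinyllithium)
Product: 5 1‑hydroxy‑1‑[(1S)‑4‑methylcyclohex‑3‑en‑1‑yl]propan‑2‑one
Conditions: 4, t‑BuLi, THF, −78→0 °C; add 3, −78 °C; then 1 M HCl, THF, 0 °C→rt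
Reagents that add atoms: water, O
Why: Acyl‑anion (1‑ethoxyvinyllithium) 1,2‑addition to the aldehyde, then enol‑ether hydrolysis to the α‑hydroxy methyl ketone; addition at −78 °C is faster than enolisation, so C1 is kept, and the new carbinol centre is inconsequential.

**Step 3**
Reactants: 5
Product: 6 1‑bromo‑1‑[(1S)‑4‑methylcyclohex‑3‑en‑1‑yl]propan‑2‑one
Conditions: CBr4 (1.3 equiv), PPh3 (1.25 equiv, added last), CH2Cl2, 0 °C
Reagents that add atoms: carbon tetrabromide, BrC(Br)(Br)Br
Why: Appel bromination of the α‑ketol gives the α‑bromo ketone (the radical precursor) and removes the free OH that would otherwise trap the seleniranium ion in Step 4.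

**Step 4**
Reactants: 6
Product: 7 1‑bromo‑1‑[(1S,3R,4R)‑4‑bromo‑4‑methyl‑3‑(phenylselanyl)cyclohexyl]propan‑2‑one
Conditions: PhSeBr (1.05 equiv), CH2Cl2, −78→−20 °C, hold until the adduct has equilibrated; used directly in Step 5 without purification
Reagents that add atoms: phenylselenenyl bromide, Br[Se]c1ccccc1
Why: Reversible anti selenobromination under thermodynamic control gives the Markovnikov trans‑diaxial adduct, where the Markovnikov and Fürst–Plattner preferences agree: the seleniranium ion forms on the face trans to the equatorial side chain and bromide opens it axially at the tertiary carbon, so C4–Br is cis and C3–SePh trans to the side chain.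

**Step 5**
Reactants: 7
Product: 8 1‑bromo‑1‑[(1S,3S,4S)‑3‑bromo‑4‑chloro‑4‑methylcyclohexyl]propan‑2‑one
Conditions: SO2Cl2 (1.1 equiv), CH2Cl2, −78→0 °C (same flask as Step 4)
Reagents that add atoms: sulfuryl chloride, ClS(Cl)(=O)=O
Why: Proposed new method: SO2Cl2 oxidises the selenide to the Se(IV) dichloride, which leaves with help from the antiperiplanar axial C4–Br to give an unsymmetrical bromonium ion on the face cis to the side chain, and chloride then captures the tertiary carbon anti to bromine, so Br ends on C3 cis to the side chain and Cl on C4 trans to it (net 1,2‑bromine shift with inversion at both carbons); the closest known reactions are Se(IV) halogenolysis in selenium‑mediated alkene dichlorination and Winstein‑type neighbouring‑bromine substitution.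

**Step 6**
Reactants: 9 allyl methyl sulfone; 10 iodomethane
Product: 11 3‑methyl‑3‑(methylsulfonyl)but‑1‑ene
Conditions: n‑BuLi (1.05 equiv), THF, −78 °C, then MeI (1.1 equiv); then n‑BuLi (1.05 equiv), −78 °C, then MeI (1.2 equiv), −78 °C→rt
Reagents that add atoms: iodomethane, CI (the second equivalent; the first is reactant 10)
Why: Two sequential α‑alkylations of the allyl‑stabilised sulfonyl carbanion, which forms in preference to the S‑methyl carbanion and alkylates at the α‑carbon, give the tertiary allyl sulfone used as the prenyl‑transfer reagent.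

**Step 7 (key step)**
Reactants: 8; 11
Product: 12 3‑[(1S,3S,4S)‑3‑bromo‑4‑chloro‑4‑methylcyclohexyl]‑6‑methylhept‑5‑en‑2‑one
Conditions: 11 (4 equiv), Ru(bpy)3Cl2 (1 mol %), 4‑MeOC6H4NPh2 (2 equiv), DMF, blue LEDs, rt
Reagents that add atoms: none
Why: Photoredox radical allylation (Keck/Zard‑type SH2′ allyl transfer): single‑electron reduction cleaves only the activated α‑keto C–Br, the α‑keto radical adds to the unsubstituted alkene terminus of 11, and loss of MeSO2• delivers the prenyl group; no base is present, so the vicinal bromochloride survives where enolate alkylation would risk E2, and no ring stereocentre is touched.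

**Step 8**
Reactants: 12
Product: 13 3‑[(1S,3S,4S)‑3‑bromo‑4‑chloro‑4‑methylcyclohexyl]‑4‑[(2S)‑3,3‑dimethyloxiran‑2‑yl]butan‑2‑one
Conditions: ent‑Shi ketone (30 mol %), Oxone, K2CO3, n‑Bu4NHSO4, MeCN/DMM–aq. borate buffer (pH ≈ 10.5), 0 °C
Reagents that add atoms: Oxone (KHSO5), OOS(=O)(=O)[O-].[K+]
Why: Shi asymmetric epoxidation of the only alkene; the chiral dioxirane sets the epoxide CH as S by reagent control, independent of the remote ring stereocentres.

**Step 9**
Reactants: 13
Product: 14 (5R)‑5‑bromo‑3‑[(1S,3S,4S)‑3‑bromo‑4‑chloro‑4‑methylcyclohexyl]‑6‑hydroxy‑6‑methylheptan‑2‑one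
Conditions: Li2NiBr4 (2 equiv), THF, 0 °C→rt
Reagents that add atoms: dilithium tetrabromonickelate, [Li+].[Li+].Br[Ni-2](Br)(Br)Br
Why: SN2 opening of the trisubstituted epoxide by soft bromide at the less substituted carbon with inversion (S epoxide → 5R bromide), leaving the tertiary alcohol.

**Step 10**
Reactants: 14
Product: 15 laucapyranoid A, (3R)‑3‑bromo‑5‑[(1S,3S,4S)‑3‑bromo‑4‑chloro‑4‑methylcyclohexyl]‑2,2,6‑trimethyl‑3,4‑dihydro‑2H‑pyran
Conditions: PPTS (10 mol %), 4 Å MS, benzene, 50 °C
Reagents that add atoms: none
Why: Acid‑catalysed hemiketalisation and dehydration of the δ‑hydroxy ketone gives the more substituted endocyclic enol ether; the side‑chain epimers converge and no stereocentre is touched.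

## Compound list

1 | isoprene | C=CC(C)=C | starting material
2 | acrolein | C=CC=O | starting material
3 | (1S)‑4‑methylcyclohex‑3‑ene‑1‑carbaldehyde | O=C[C@H]1CCC(C)=CC1 | intermediate
4 | ethyl vinyl ether | C=COCC | starting material
5 | 1‑hydroxy‑1‑[(1S)‑4‑methylcyclohex‑3‑en‑1‑yl]propan‑2‑one (carbinol epimers) | CC(=O)C(O)[C@H]1CCC(C)=CC1 | intermediate
6 | 1‑bromo‑1‑[(1S)‑4‑methylcyclohex‑3‑en‑1‑yl]propan‑2‑one (CHBr epimers) | CC(=O)C(Br)[C@H]1CCC(C)=CC1 | intermediate
7 | 1‑bromo‑1‑[(1S,3R,4R)‑4‑bromo‑4‑methyl‑3‑(phenylselanyl)cyclohexyl]propan‑2‑one | CC(=O)C(Br)[C@H]1CC[C@@](C)(Br)[C@H]([Se]c2ccccc2)C1 | intermediate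
8 | 1‑bromo‑1‑[(1S,3S,4S)‑3‑bromo‑4‑chloro‑4‑methylcyclohexyl]propan‑2‑one | CC(=O)C(Br)[C@H]1CC[C@](C)(Cl)[C@@H](Br)C1 | intermediate
9 | allyl methyl sulfone | C=CCS(C)(=O)=O | starting material
10 | iodomethane | CI | starting material
11 | 3‑methyl‑3‑(methylsulfonyl)but‑1‑ene | C=CC(C)(C)S(C)(=O)=O | intermediate
12 | 3‑[(1S,3S,4S)‑3‑bromo‑4‑chloro‑4‑methylcyclohexyl]‑6‑methylhept‑5‑en‑2‑one | CC(=O)C(CC=C(C)C)[C@H]1CC[C@](C)(Cl)[C@@H](Br)C1 | intermediate
13 | 3‑[(1S,3S,4S)‑3‑bromo‑4‑chloro‑4‑methylcyclohexyl]‑4‑[(2S)‑3,3‑dimethyloxiran‑2‑yl]butan‑2‑one | CC(=O)C(C[C@@H]2OC2(C)C)[C@H]1CC[C@](C)(Cl)[C@@H](Br)C1 | intermediate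
14 | (5R)‑5‑bromo‑3‑[(1S,3S,4S)‑3‑bromo‑4‑chloro‑4‑methylcyclohexyl]‑6‑hydroxy‑6‑methylheptan‑2‑one | CC(=O)C(C[C@@H](Br)C(C)(C)O)[C@H]1CC[C@](C)(Cl)[C@@H](Br)C1 | intermediate
15 | laucapyranoid A | CC1=C([C@H]2CC[C@](C)(Cl)[C@@H](Br)C2)C[C@@H](Br)C(C)(C)O1 | target

## Summary

Total steps: 10. Longest linear sequence: 9 (Steps 1–5 and 7–10; Step 6 is a one‑step side branch). Steps 4 and 5 are run in one flask.

Steps most likely to fail, with fallbacks:

1. **Step 5.** Chloride may instead open the bromonium ion diaxially at the secondary carbon (the Fürst–Plattner mode), giving the 3‑chloro‑4‑bromo regioisomer, or Br+ may be lost. Fallback: reverse the order in which the ring centres are set.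
   - Add BrCl (Bu4N+ BrCl2−) to the O‑acetate of ent‑5; normal diaxial Markovnikov addition gives the 3S,4S centres with the wrong C1.
   - Erase C1 by dehydrating the ketol to the alkylidene ketone.
   - Reset C1 by conjugate hydride delivery anti to the axial C3–Br (Stryker's reagent), and quench the enolate with NBS to reach 8.
2. **Step 7.** Hydrodebromination of the α‑keto radical, sulfonyl‑radical isomerisation of 11 to unreactive prenyl methyl sulfone, or reduction of the vicinal bromochloride may compete. Fallback: Kharasch atom‑transfer addition of 8 to 2‑methylbut‑3‑en‑2‑ol, which gives 14 directly as C5 epimers; cyclise as in Step 10 and separate the diastereomeric pyrans. This loses reagent control at C–Br.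
3. **Step 9.** Bromide may attack the tertiary epoxide carbon, or the ketone oxygen may open the epoxide first. Fallback: switch to an electrophilic route, a catalyst‑controlled 6‑endo bromo‑ketalisation of 12 (NBS, chiral phosphoric acid or chiral Lewis base, MeOH) followed by PPTS‑mediated loss of MeOH.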